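## Retrosynthetic overview

- Numbering (germacrane): C1 furanone C=O, C2 furanone CH, C3 furanone C–O, C4(C15)=C5 Z-alkene, C6 lactone O–CH, C7 ring-fusion CH, C8 ester CH, C9 CH2, C10 quaternary C–O (C14 methyl), C11(=C13)–C12 methylene lactone. End game: 26 ⇐ selenoxide elimination (C11=C13) ⇐ C8 acylation ⇐ bicyclic furanone 21.
- Key disconnection C1–C10 (and, in the same operation, O–C3): 21 ⇐ open-chain ynal/methyl ketone 19 by carbene-catalysed polarity reversal of the aldehyde carbon C1. Enabling feature: in the furanone ring (O, C3, C2, C1, C10) the C1 ketone sits next to the oxygen-bearing quaternary C10, a latent α-ketol made of an aldehyde carbon and a ketone carbon, and the ring O–C3 bond is the 1,4-adduct of that C10 oxygen to a C2≡C3 ynone.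
- 19 ⇐ trans α-methylene lactone 16 (methylene masked as a selenide, C1 and C10 unmasked); 16 ⇐ C6–C7 bond and lactone by anti 2-(alkoxycarbonyl)allylboration of Z-enynal 6 with allylboronate 14.
- 6 ⇐ Sonogashira coupling of Z-iodide 3 with 4; 14 ⇐ alkynoate 11 (syn hydroalumination, borylmethylation) ⇐ 8 + 9 (asymmetric alkynylation sets C8).
- Ring order: γ-lactone (step 8), then in one step the ten-membered carbocycle (C1–C10) and the furanone with its nine-membered oxa-bridge (O–C3) (step 12).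

Key step: step 12

Remark: the C11 configuration of the selenide adducts 17–25 is left undefined, because step 15 erases it.

## Route

Step 1
Reactants: 1 but-2-yn-1-ol
Product: 3 (2Z)-3-iodobut-2-en-1-ol, via cyclic alkenylalanate 2 (not isolated)
Conditions: NaAlH2(OCH2CH2OMe)2, Et2O, 0 → 25 °C; then I2, THF, −78 → 0 °C
Reagents that add atoms: iodine, II
Why: Hydroxyl-directed trans-hydroalumination of the propargylic alcohol places aluminium on C3 in a five-membered alanate, and iodinolysis with retention gives the Z-iodide, which fixes the later C4=C5 geometry (C3 and C6 cis).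

Step 2
Reactants: 3 (2Z)-3-iodobut-2-en-1-ol; 4 tert-butyldimethyl(prop-2-yn-1-yloxy)silane
Product: 5 (2Z)-6-[(tert-butyldimethylsilyl)oxy]-3-methylhex-2-en-4-yn-1-ol
Conditions: PdCl2(PPh3)2 (3 mol %), CuI (6 mol %), Et3N, THF, 25 °C
Reagents that add atoms: none
Why: Sonogashira coupling of an alkenyl iodide with a terminal alkyne proceeds with retention of the Z geometry and tolerates the free alcohol and the silyl ether.

Step 3
Reactants: 5 (2Z)-6-[(tert-butyldimethylsilyl)oxy]-3-methylhex-2-en-4-yn-1-ol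
Product: 6 (2Z)-6-[(tert-butyldimethylsilyl)oxy]-3-methylhex-2-en-4-ynal
Conditions: MnO2 (activated, excess), CH2Cl2, 25 °C
Reagents that add atoms: none
Why: MnO2 oxidises the allylic alcohol selectively to the enal under neutral conditions, which should avoid over-oxidation and Z to E isomerisation.

Step 4
Reactants: 7 ethyl 2-(2-methyl-1,3-dioxolan-2-yl)acetate
Product: 8 2-(2-methyl-1,3-dioxolan-2-yl)acetaldehyde
Conditions: iBu2AlH (1.05 equiv), CH2Cl2, −78 °C; aqueous Rochelle salt
Reagents that add atoms: none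
Why: At −78 °C the tetrahedral aluminium hemiacetal, stabilised by the neighbouring dioxolane oxygen, survives until work-up, so the partial hydride reduction of the ester stops at the aldehyde.

Step 5
Reactants: 8 2-(2-methyl-1,3-dioxolan-2-yl)acetaldehyde; 9 methyl prop-2-ynoate
Product: 10 methyl (4R)-4-hydroxy-5-(2-methyl-1,3-dioxolan-2-yl)pent-2-ynoate
Conditions: Me2Zn (3 equiv), (S,S)-ProPhenol (20 mol %), Ph3P=O (40 mol %), toluene, 4 °C
Reagents that add atoms: none
Why: Zinc–ProPhenol-catalysed asymmetric alkynylation adds the zinc acetylide of the propiolate to one enantioface of the aldehyde and sets C8 (R) by catalyst control; the S,S ligand is assumed to be the enantiomer that gives the 4R carbinol, and its antipode is used if the sense proves opposite.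

Step 6
Reactants: 10 methyl (4R)-4-hydroxy-5-(2-methyl-1,3-dioxolan-2-yl)pent-2-ynoate
Product: 11 methyl (4R)-5-(2-methyl-1,3-dioxolan-2-yl)-4-[(triisopropylsilyl)oxy]pent-2-ynoate
Conditions: iPr3SiOTf, 2,6-lutidine, CH2Cl2, −78 → 0 °C
Reagents that add atoms: triisopropylsilyl trifluoromethanesulfonate, CC(C)[Si](OS(=O)(=O)C(F)(F)F)(C(C)C)C(C)C
Why: Silylation of the secondary propargylic alcohol with a silyl triflate and a hindered pyridine base gives an ether that should outlast the acid of step 10 and resist β-elimination next to the later C10 ketone.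

Step 7
Reactants: 11 methyl (4R)-5-(2-methyl-1,3-dioxolan-2-yl)-4-[(triisopropylsilyl)oxy]pent-2-ynoate; 12 2-(iodomethyl)-4,4,5,5-tetramethyl-1,3,2-dioxaborolane
Product: 14 methyl (2Z,4R)-5-(2-methyl-1,3-dioxolan-2-yl)-2-[(4,4,5,5-tetramethyl-1,3,2-dioxaborolan-2-yl)methyl]-4-[(triisopropylsilyl)oxy]pent-2-enoate, via alkenylalane 13 (not isolated)
Conditions: iBu2AlH (1.3 equiv), MeCu (10 mol %, from CuI and MeLi), HMPA/THF, −50 °C; then 12, −50 → 25 °C
Reagents that add atoms: none
Why: Copper-catalysed conjugate hydride addition to the alkynoate is a syn hydrometalation (H on C7 cis to aluminium on C11), and alkylation of the α-alumino enoate by the iodomethylboronate with retention gives the allylboronate with C8 cis to the ester and trans to CH2B, the geometry an anti allylboration needs.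

Step 8
Reactants: 6 (2Z)-6-[(tert-butyldimethylsilyl)oxy]-3-methylhex-2-en-4-ynal; 14 methyl (2Z,4R)-5-(2-methyl-1,3-dioxolan-2-yl)-2-[(4,4,5,5-tetramethyl-1,3,2-dioxaborolan-2-yl)methyl]-4-[(triisopropylsilyl)oxy]pent-2-enoate
Product: 16 (4S,5R)-5-[(1Z)-5-[(tert-butyldimethylsilyl)oxy]-2-methylpent-1-en-3-yn-1-yl]-3-methylidene-4-[(1R)-2-(2-methyl-1,3-dioxolan-2-yl)-1-[(triisopropylsilyl)oxy]ethyl]oxolan-2-one, via homoallylic borate 15 (not isolated)
Conditions: toluene, 80 °C; then pTsOH·H2O (10 mol %), 25 °C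
Reagents that add atoms: none
Why: Carbonyl 2-(alkoxycarbonyl)allylboration through a closed six-membered chair transition state with the C8 branch equatorial gives the 6,7-anti adduct, whose borate lactonises to the trans γ-lactone with the exocyclic methylene; the face of the allyl unit is set by the C8 centre (C8–H eclipsing the alkene to avoid A(1,3) strain with the cis ester, the aldehyde adding anti to the C9 branch with the silyloxy group outside), which should give the C6 and C7 configurations of the target.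

Step 9
Reactants: 16 (4S,5R)-5-[(1Z)-5-[(tert-butyldimethylsilyl)oxy]-2-methylpent-1-en-3-yn-1-yl]-3-methylidene-4-[(1R)-2-(2-methyl-1,3-dioxolan-2-yl)-1-[(triisopropylsilyl)oxy]ethyl]oxolan-2-one
Product: 17 (3RS,4S,5R)-5-[(1Z)-5-[(tert-butyldimethylsilyl)oxy]-2-methylpent-1-en-3-yn-1-yl]-4-[(1R)-2-(2-methyl-1,3-dioxolan-2-yl)-1-[(triisopropylsilyl)oxy]ethyl]-3-[(phenylselanyl)methyl]oxolan-2-one
Conditions: PhSeH (1.2 equiv), Et3N (10 mol %), CH2Cl2, 0 °C
Reagents that add atoms: benzeneselenol, [SeH]c1ccccc1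
Why: Michael addition of the selenol masks the α-methylene lactone, the only carbene-reactive acceptor of the molecule, as a β-seleno lactone whose new C11 centre is inconsequential.

Step 10
Reactants: 17 (3RS,4S,5R)-5-[(1Z)-5-[(tert-butyldimethylsilyl)oxy]-2-methylpent-1-en-3-yn-1-yl]-4-[(1R)-2-(2-methyl-1,3-dioxolan-2-yl)-1-[(triisopropylsilyl)oxy]ethyl]-3-[(phenylselanyl)methyl]oxolan-2-one
Product: 18 (3RS,4S,5R)-5-[(1Z)-5-hydroxy-2-methylpent-1-en-3-yn-1-yl]-4-[(1R)-3-oxo-1-[(triisopropylsilyl)oxy]butyl]-3-[(phenylselanyl)methyl]oxolan-2-one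
Conditions: HCl (1 M aq)/THF 1:4, 25 °C
Reagents that add atoms: water, O
Why: Dilute aqueous acid hydrolyses the dioxolane and the primary propargylic silyl ether, while the hindered secondary triisopropylsilyl ether, the selenide and the lactone should survive.

Step 11
Reactants: 18 (3RS,4S,5R)-5-[(1Z)-5-hydroxy-2-methylpent-1-en-3-yn-1-yl]-4-[(1R)-3-oxo-1-[(triisopropylsilyl)oxy]butyl]-3-[(phenylselanyl)methyl]oxolan-2-one
Product: 19 (3RS,4S,5R)-5-[(1Z)-2-methyl-5-oxopent-1-en-3-yn-1-yl]-4-[(1R)-3-oxo-1-[(triisopropylsilyl)oxy]butyl]-3-[(phenylselanyl)methyl]oxolan-2-one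
Conditions: MnO2 (activated, excess), CH2Cl2, 25 °C; used at once
Reagents that add atoms: none
Why: MnO2 oxidises the activated propargylic alcohol to the ynal and leaves the methyl ketone, the selenide and the silyl ether untouched.

Step 12
Reactants: 19 (3RS,4S,5R)-5-[(1Z)-2-methyl-5-oxopent-1-en-3-yn-1-yl]-4-[(1R)-3-oxo-1-[(triisopropylsilyl)oxy]butyl]-3-[(phenylselanyl)methyl]oxolan-2-one
Product: 21 (6R,7S,8R,10R,11RS)-3,10-epoxy-1-oxo-13-(phenylselanyl)-8-[(triisopropylsilyl)oxy]germacra-2,4Z-dien-12,6-olide, via ten-membered ketol 20 (not isolated)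
Conditions: 2-(pentafluorophenyl)-6,7-dihydro-5H-pyrrolo[2,1-c][1,2,4]triazol-2-ium tetrafluoroborate (20 mol %), iPr2NEt (20 mol %), 4 Å molecular sieves, toluene, 40 °C, slow addition of 19 (final 0.002 M)
Reagents that add atoms: none
Why: Proposed new method: the triazolylidene adds to the ynal carbon C1, proton transfer gives the acyl-anion equivalent, this adds to the C10 methyl ketone (crossed aldehyde–ketone benzoin) and releases the carbene to give ketol 20, whose C10 hydroxyl then adds to C3 of the ynone (transannular oxa-Michael, protonation at C2) to give the 3(2H)-furanone; the closest known reaction types are the carbene-catalysed intramolecular crossed benzoin of aldehydes with ketones to tertiary α-ketols (five- and six-membered rings), the macrocyclic Stetter reaction, and the base- or gold-catalysed cyclisation of α′-hydroxy ynones to 3(2H)-furanones, none of which has been shown with an ynal donor or for a ten-membered ring. The carbocycle closes by a 10-exo-trig addition of C1 to the C10 carbonyl, and the furanone, with the nine-membered oxa-bridge, by a 5-endo-dig addition of the oxygen to C3. C10 is the only new stereocentre and is set by the substrate: the benzoin step is reversible, and the 10R ketol is the one expected to bring its hydroxyl over C3 with the C14 methyl outside and with the C8 silyloxy group and the trans-lactone on the convex face of the ansa chain, so that the irreversible, strain-releasing oxa-Michael step should drain the equilibrating ketols into the 10R series. The step needs acyl-carbon (C1) reactivity of the carbene–ynal adduct over its internal redox and C3 (homoenolate) pathways, which the electron-poor N-pentafluorophenyl carbene, the aprotic medium free of protic nucleophiles and the absence of any Michael acceptor (methylene masked as the selenide) are meant to secure. Ring closure over oligomerisation is favoured by high dilution and by the Z-enyne and the trans-lactone, which fix six of the ten ring atoms in a turn holding C1 near C10, and the weak amine base avoids β-elimination of the C8 silyloxy group.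

Step 13
Reactants: 21 (6R,7S,8R,10R,11RS)-3,10-epoxy-1-oxo-13-(phenylselanyl)-8-[(triisopropylsilyl)oxy]germacra-2,4Z-dien-12,6-olide
Product: 22 (6R,7R,8R,10R,11RS)-3,10-epoxy-8-hydroxy-1-oxo-13-(phenylselanyl)germacra-2,4Z-dien-12,6-olide
Conditions: HF·pyridine, THF/pyridine, 0 → 25 °C
Reagents that add atoms: none
Why: Fluoride cleaves the Si–O bond of the secondary silyl ether under mildly acidic conditions that should spare the lactone, the furanone (a vinylogous ester) and the selenide.

Step 14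
Reactants: 22 (6R,7R,8R,10R,11RS)-3,10-epoxy-8-hydroxy-1-oxo-13-(phenylselanyl)germacra-2,4Z-dien-12,6-olide; 23 (2S)-2-methylbutanoic acid
Product: 24 (6R,7R,8R,10R,11RS)-3,10-epoxy-8-[(2S)-2-methylbutanoyloxy]-1-oxo-13-(phenylselanyl)germacra-2,4Z-dien-12,6-olide
Conditions: DCC (1.5 equiv), DMAP (0.2 equiv), CH2Cl2, 0 → 25 °C
Reagents that add atoms: none
Why: Steglich esterification acylates the C8 secondary alcohol with the enantiopure acid at low temperature, where the α-stereocentre of the acid should not epimerise and C8 is untouched.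

Step 15
Reactants: 24 (6R,7R,8R,10R,11RS)-3,10-epoxy-8-[(2S)-2-methylbutanoyloxy]-1-oxo-13-(phenylselanyl)germacra-2,4Z-dien-12,6-olide
Product: 26 (6R,7R,8R,10R)-3,10-epoxy-8-[(2S)-2-methylbutanoyloxy]-1-oxogermacra-2,4Z,11(13)-trien-12,6-olide (CNP0174601.1), via selenoxide 25 (not isolated)
Conditions: NaIO4 (1.5 equiv), NaHCO3, THF/H2O 3:1, 0 → 25 °C
Reagents that add atoms: none
Why: Oxidation of the selenide to the selenoxide and its syn elimination at room temperature, which can only take the C11 hydrogen, regenerates the exocyclic C11=C13 methylene, and periodate is chosen so that no peracid-type oxidant of the C4=C5 alkene is formed.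

## Compound list

1 | but-2-yn-1-ol | CC#CCO | starting material
2 | sodium 2,2-bis(2-methoxyethoxy)-3-methyl-2,5-dihydro-1,2-oxaluminol-2-uide (cyclic Z-alkenylalanate) | CC1=CCO[Al-]1(OCCOC)OCCOC.[Na+] | intermediate
3 | (2Z)-3-iodobut-2-en-1-ol | C/C(I)=C/CO | intermediate
4 | tert-butyldimethyl(prop-2-yn-1-yloxy)silane | C#CCO[Si](C)(C)C(C)(C)C | starting material
5 | (2Z)-6-[(tert-butyldimethylsilyl)oxy]-3-methylhex-2-en-4-yn-1-ol | C/C(C#CCO[Si](C)(C)C(C)(C)C)=C/CO | intermediate
6 | (2Z)-6-[(tert-butyldimethylsilyl)oxy]-3-methylhex-2-en-4-ynal | C/C(C#CCO[Si](C)(C)C(C)(C)C)=C/C=O | intermediate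
7 | ethyl 2-(2-methyl-1,3-dioxolan-2-yl)acetate | CCOC(=O)CC1(C)OCCO1 | starting material
8 | 2-(2-methyl-1,3-dioxolan-2-yl)acetaldehyde | O=CCC1(C)OCCO1 | intermediate
9 | methyl prop-2-ynoate | C#CC(=O)OC | starting material
10 | methyl (4R)-4-hydroxy-5-(2-methyl-1,3-dioxolan-2-yl)pent-2-ynoate | COC(=O)C#C[C@H](O)CC1(C)OCCO1 | intermediate
11 | methyl (4R)-5-(2-methyl-1,3-dioxolan-2-yl)-4-[(triisopropylsilyl)oxy]pent-2-ynoate | COC(=O)C#C[C@H](O[Si](C(C)C)(C(C)C)C(C)C)CC1(C)OCCO1 | intermediate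
12 | 2-(iodomethyl)-4,4,5,5-tetramethyl-1,3,2-dioxaborolane | ICB1OC(C)(C)C(C)(C)O1 | starting material
13 | methyl (2E,4R)-2-(diisobutylalumanyl)-5-(2-methyl-1,3-dioxolan-2-yl)-4-[(triisopropylsilyl)oxy]pent-2-enoate | COC(=O)/C([Al](CC(C)C)CC(C)C)=C\[C@H](O[Si](C(C)C)(C(C)C)C(C)C)CC1(C)OCCO1 | intermediate
14 | methyl (2Z,4R)-5-(2-methyl-1,3-dioxolan-2-yl)-2-[(4,4,5,5-tetramethyl-1,3,2-dioxaborolan-2-yl)methyl]-4-[(triisopropylsilyl)oxy]pent-2-enoate | COC(=O)/C(CB1OC(C)(C)C(C)(C)O1)=C\[C@H](O[Si](C(C)C)(C(C)C)C(C)C)CC2(C)OCCO2 | intermediate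
15 | methyl (3S,4R,5Z)-9-[(tert-butyldimethylsilyl)oxy]-6-methyl-2-methylidene-3-[(1R)-2-(2-methyl-1,3-dioxolan-2-yl)-1-[(triisopropylsilyl)oxy]ethyl]-4-[(4,4,5,5-tetramethyl-1,3,2-dioxaborolan-2-yl)oxy]non-5-en-7-ynoate | C=C(C(=O)OC)[C@@H]([C@H](OB1OC(C)(C)C(C)(C)O1)/C=C(/C)C#CCO[Si](C)(C)C(C)(C)C)[C@H](O[Si](C(C)C)(C(C)C)C(C)C)CC2(C)OCCO2 | intermediate
16 | (4S,5R)-5-[(1Z)-5-[(tert-butyldimethylsilyl)oxy]-2-methylpent-1-en-3-yn-1-yl]-3-methylidene-4-[(1R)-2-(2-methyl-1,3-dioxolan-2-yl)-1-[(triisopropylsilyl)oxy]ethyl]oxolan-2-one | C=C1C(=O)O[C@H](/C=C(/C)C#CCO[Si](C)(C)C(C)(C)C)[C@H]1[C@H](O[Si](C(C)C)(C(C)C)C(C)C)CC2(C)OCCO2 | intermediate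
17 | (3RS,4S,5R)-5-[(1Z)-5-[(tert-butyldimethylsilyl)oxy]-2-methylpent-1-en-3-yn-1-yl]-4-[(1R)-2-(2-methyl-1,3-dioxolan-2-yl)-1-[(triisopropylsilyl)oxy]ethyl]-3-[(phenylselanyl)methyl]oxolan-2-one | O=C1O[C@H](/C=C(/C)C#CCO[Si](C)(C)C(C)(C)C)[C@@H]([C@H](O[Si](C(C)C)(C(C)C)C(C)C)CC2(C)OCCO2)C1C[Se]c1ccccc1 | intermediate
18 | (3RS,4S,5R)-5-[(1Z)-5-hydroxy-2-methylpent-1-en-3-yn-1-yl]-4-[(1R)-3-oxo-1-[(triisopropylsilyl)oxy]butyl]-3-[(phenylselanyl)methyl]oxolan-2-one | O=C1O[C@H](/C=C(/C)C#CCO)[C@@H]([C@H](O[Si](C(C)C)(C(C)C)C(C)C)CC(C)=O)C1C[Se]c1ccccc1 | intermediate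
19 | (3RS,4S,5R)-5-[(1Z)-2-methyl-5-oxopent-1-en-3-yn-1-yl]-4-[(1R)-3-oxo-1-[(triisopropylsilyl)oxy]butyl]-3-[(phenylselanyl)methyl]oxolan-2-one | O=C1O[C@H](/C=C(/C)C#CC=O)[C@@H]([C@H](O[Si](C(C)C)(C(C)C)C(C)C)CC(C)=O)C1C[Se]c1ccccc1 | intermediate
20 | (6R,7S,8R,10R,11RS)-10-hydroxy-1-oxo-13-(phenylselanyl)-8-[(triisopropylsilyl)oxy]germacr-4Z-en-2-yn-12,6-olide (ten-membered ring C1–C10 with C2≡C3) | c1ccccc1[Se]CC1C(=O)O[C@@H]2/C=C(/C)C#CC(=O)[C@](C)(O)C[C@@H](O[Si](C(C)C)(C(C)C)C(C)C)[C@@H]12 | intermediate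
21 | (6R,7S,8R,10R,11RS)-3,10-epoxy-1-oxo-13-(phenylselanyl)-8-[(triisopropylsilyl)oxy]germacra-2,4Z-dien-12,6-olide (the target with OSi(iPr)3 at C8 and CH–CH2SePh at C11) | c1ccccc1[Se]CC1C(=O)O[C@@H]2/C=C(/C)C3=CC(=O)[C@@](C)(C[C@@H](O[Si](C(C)C)(C(C)C)C(C)C)[C@@H]12)O3 | intermediate
22 | (6R,7R,8R,10R,11RS)-3,10-epoxy-8-hydroxy-1-oxo-13-(phenylselanyl)germacra-2,4Z-dien-12,6-olide | c1ccccc1[Se]CC1C(=O)O[C@@H]2/C=C(/C)C3=CC(=O)[C@@](C)(C[C@@H](O)[C@@H]12)O3 | intermediate
23 | (2S)-2-methylbutanoic acid | CC[C@H](C)C(=O)O | starting material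
24 | (6R,7R,8R,10R,11RS)-3,10-epoxy-8-[(2S)-2-methylbutanoyloxy]-1-oxo-13-(phenylselanyl)germacra-2,4Z-dien-12,6-olide | c1ccccc1[Se]CC1C(=O)O[C@@H]2/C=C(/C)C3=CC(=O)[C@@](C)(C[C@@H](OC(=O)[C@@H](C)CC)[C@@H]12)O3 | intermediate
25 | Se-oxide of 24 (13-(phenylseleninyl) compound) | O=[Se](c1ccccc1)CC1C(=O)O[C@@H]2/C=C(/C)C3=CC(=O)[C@@](C)(C[C@@H](OC(=O)[C@@H](C)CC)[C@@H]12)O3 | intermediate
26 | (6R,7R,8R,10R)-3,10-epoxy-8-[(2S)-2-methylbutanoyloxy]-1-oxogermacra-2,4Z,11(13)-trien-12,6-olide (CNP0174601.1) | C=C1C(=O)O[C@@H]2/C=C(/C)C3=CC(=O)[C@@](C)(C[C@@H](OC(=O)[C@@H](C)CC)[C@@H]12)O3 | target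

## Step count

Total steps: 15. Longest linear sequence: 12 steps (7 → 26, steps 4–15); the branch 1 → 6 has 3 steps.

## Steps most likely to fail

**Step 12 (proposed new method).** The carbene–ynal adduct may discharge through internal redox (protonation at C3 to an enoyl azolium) or through its C3 carbon faster than its acyl carbon closes the strained ten-membered ring, and facial control at C10 may be incomplete. The fallback uses known chemistry; it sets out from 19 and comes back at 21. A reductive keto–aldehyde pinacol macrocyclisation with SmI2 (THF, high dilution, −78 → 0 °C; the conjugated aldehyde is reduced first and its ketyl adds to the samarium-bound C10 ketone) should give the ten-membered propargylic 1,10-diol F1. MnO2 then oxidises only its secondary propargylic alcohol to ketol 20. Ketol 20 is cyclised to 21 with (4-CF3C6H4)3PAuCl/AgOTf (5 mol %, toluene, 25 °C), the established 5-endo-dig cyclisation of hydroxy ynones to 3(2H)-furanones. Any C10 epimer would be separated at 21.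

**Step 8.** The uncatalysed allylboration of the ester-deactivated, hindered boronate may be so slow that enal 6 isomerises from Z to E, and the C8 centre may give poor π-facial discrimination.

**Step 5.** The enolisable, unbranched aldehyde 8 may undergo aldol self-condensation under the zinc alkoxide conditions, and the enantioselectivity may be insufficient. The fallback sets out from 7 and comes back at 11. Ester 7 is converted with MeNHOMe·HCl/iPrMgCl into the N-methoxy-N-methylamide F2, and lithium (trimethylsilyl)acetylide gives the ynone F3. Noyori asymmetric transfer hydrogenation (RuCl[(R,R)-TsDPEN](p-cymene), iPrOH, 25 °C) should give the (R)-propargylic alcohol F4. iPr3SiOTf/2,6-lutidine gives the silyl ether F5, K2CO3/MeOH removes the alkynyl silane to give the terminal alkyne F6, and n-BuLi followed by ClCO2Me gives 11.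

## Further compounds

F1 | step 12 | (6R,7S,8R,10R,11RS)-1,10-dihydroxy-13-(phenylselanyl)-8-[(triisopropylsilyl)oxy]germacr-4Z-en-2-yn-12,6-olide (C1 epimers) | c1ccccc1[Se]CC1C(=O)O[C@@H]2/C=C(/C)C#CC(O)[C@](C)(O)C[C@@H](O[Si](C(C)C)(C(C)C)C(C)C)[C@@H]12
F2 | step 5 | N-methoxy-N-methyl-2-(2-methyl-1,3-dioxolan-2-yl)acetamide | CON(C)C(=O)CC1(C)OCCO1
F3 | step 5 | 1-(2-methyl-1,3-dioxolan-2-yl)-4-(trimethylsilyl)but-3-yn-2-one | C[Si](C)(C)C#CC(=O)CC1(C)OCCO1
F4 | step 5 | (2R)-1-(2-methyl-1,3-dioxolan-2-yl)-4-(trimethylsilyl)but-3-yn-2-ol | C[Si](C)(C)C#C[C@H](O)CC1(C)OCCO1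
F5 | step 5 | triisopropyl{[(2R)-1-(2-methyl-1,3-dioxolan-2-yl)-4-(trimethylsilyl)but-3-yn-2-yl]oxy}silane | C[Si](C)(C)C#C[C@H](O[Si](C(C)C)(C(C)C)C(C)C)CC1(C)OCCO1
F6 | step 5 | triisopropyl{[(2R)-1-(2-methyl-1,3-dioxolan-2-yl)but-3-yn-2-yl]oxy}silane | C#C[C@H](O[Si](C(C)C)(C(C)C)C(C)C)CC1(C)OCCO1
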